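**Plan**

- Labels used throughout (decalin half, eudesmane numbering): C10 = methyl-bearing quaternary carbon, C5 = ring-fusion CH, C4 = methylidene carbon, C7 = carbon bearing the pyran; ring A = C1–C5 + C10, ring B = C5–C10.
- Cuts: (a) O–C(spiro) and CH2–CH2 of the dihydropyran (retro-hetero-Diels–Alder) give enal 13 and (+)-alantolactone 14; (b) the C7–side-chain bond, together with excision of C8 from ring B, leads to cyclopropanol 8 on a cis-hydrindane; (c) C4–C5 and C1–C10 lead to 2-methylcyclopent-2-enone 2 and alkyne 1.
- Forward: ring A is annulated onto the cyclopentenone, whose five-membered ring is the future ring B. C8 is added as a cyclopropane across C9–C7, the cyclopropanol is opened to ring B with coupling of a masked acrolein at C7, C9 is deoxygenated, the enal is freed and joined to 14.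
- Enabling feature: ring B carries its one substituent on C7, 1,3 to C9, and C9 is flanked by the quaternary C10. A C9 ketone therefore enolises only toward C7, and scission of the C9–C7 bond of the derived cyclopropanol puts the radical on C7 alone.
- Stereochemistry: C5 from the chiral copper catalyst, C10 from the cis-only ring closure, C7 from attack on the convex face of the cis-fused bicycle, the spiro carbon from the convex face of 14, whose four centres come from the chiral pool.

Key step: step 5

Assumption: (+)-alantolactone of the natural configuration and 2-bromo-3,3-diethoxyprop-1-ene are bought; the ligand enantiomer in step 1 is the one that gives the 3R adduct.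

**Route**

Step 1
Reactants: 1 5-chloropent-1-yne; 2 2-methylcyclopent-2-en-1-one
Product: 4 (3R)-3-(5-chloropent-1-en-2-yl)-2-methylcyclopentan-1-one (C2 epimers), via alkenylalane 3 (not isolated)
Conditions: i-Bu2AlH, NiCl2(dppp) (3 mol %), THF, 22 °C; then 2, Cu(OTf)2 (5 mol %), chiral BINOL-derived phosphoramidite (10 mol %), Et2O, −30 °C; aq. HCl
Reagents that add atoms: none
Why: nickel-catalysed hydroalumination with the dppp ligand places aluminium on the internal alkyne carbon, and the copper-catalysed asymmetric conjugate addition then transfers this 1,1-disubstituted alkenyl group to the β-carbon of the enone under control of the chiral phosphoramidite (3R, the future C5), while the C2 configuration is irrelevant because it is erased in step 2.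

Step 2
Reactants: 4 (3R)-3-(5-chloropent-1-en-2-yl)-2-methylcyclopentan-1-one
Product: 5 (3aS,7aR)-7a-methyl-4-methylideneoctahydro-1H-inden-1-one
Conditions: t-BuOK, t-BuOH/THF, 25 °C
Reagents that add atoms: none
Why: methylenecyclohexane annulation by intramolecular enolate alkylation, in which the more substituted potassium enolate closes ring A by 6-exo-tet displacement of chloride and the short tether can reach only the enolate face on which it sits, so the quaternary C10 should form with a cis ring fusion (H-5 and methyl cis).

Step 3
Reactants: 5 (3aS,7aR)-7a-methyl-4-methylideneoctahydro-1H-inden-1-one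
Product: 6 trimethyl{[(3aS,7aR)-7a-methyl-4-methylidene-3a,4,5,6,7,7a-hexahydro-3H-inden-1-yl]oxy}silane
Conditions: LiN(i-Pr)2, THF, −78 °C; then Me3SiCl, −78 → 0 °C
Reagents that add atoms: chlorotrimethylsilane, C[Si](C)(C)Cl
Why: the ketone has a single enolisable position because C10 is quaternary, so deprotonation and O-silylation of the lithium enolate should give one silyl enol ether, C9=C7.

Step 4
Reactants: 6 silyl enol ether
Product: 8 tricyclic cyclopropanol (cis-hydrindane of 5 with a CH2 bridging C1 and C2 and OH on C1), via siloxycyclopropane 7 (not isolated)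
Conditions: Et2Zn, CH2I2, CH2Cl2, 0 °C; then K2CO3 (cat.), MeOH, 0 °C
Reagents that add atoms: diiodomethane, ICI
Why: Simmons–Smith cyclopropanation with the electrophilic Et2Zn/CH2I2 carbenoid, which should take the electron-rich silyl enol ether in preference to the C4 methylidene when used in slight excess at 0 °C, followed by mild methanolysis of the Si–O bond; the two cyclopropane stereocentres (expected on the methyl face) are of no consequence because both are erased in step 5.

Step 5
Reactants: 8 tricyclic cyclopropanol; 9 2-bromo-3,3-diethoxyprop-1-ene
Product: 10 (3R,4aS,8aR)-3-(3,3-diethoxyprop-1-en-2-yl)-8a-methyl-5-methylideneoctahydronaphthalen-1(2H)-one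
Conditions: 4CzIPN (3 mol %), NiBr2(dme) (10 mol %), 4,4′-di-tert-butyl-2,2′-bipyridine (12 mol %), K2HPO4, MeCN, blue LEDs, 25 °C
Reagents that add atoms: none
Why: Proposed new method: single-electron oxidation of the cyclopropanol O–H (excited 4CzIPN, phosphate as proton acceptor) gives the C9 alkoxy radical, whose strain-driven β-scission of the internal C9–C7 bond turns the five-membered ring into the six-membered ring B as a C9 ketone and leaves a secondary radical on C7; this radical is captured by the alkenylnickel bromide formed from zerovalent nickel and 9, reductive elimination from trivalent nickel makes the C7–side-chain bond, and the reduced photocatalyst returns monovalent nickel to the zerovalent state. The closest known reaction types are the photoredox/nickel ring-opening alkenylation and arylation of monocyclic cyclopropanols and the FeCl3- or manganese-mediated oxidative ring expansion of 1-siloxy- and 1-hydroxybicyclo[n.1.0]alkanes to β-functionalised cycloalkanones; their combination on a fused cyclopropanol is new. No ring is closed by bond formation: ring B arises by ring enlargement, the one-carbon bridge C8 of the cyclopropane being taken into the ring when the C9–C7 bond breaks. The new stereocentre C7 is set by substrate control, nickel and hence the alkenyl group arriving on the convex face of the cis-decalin (the face of H-5 and the C10 methyl, away from C4 of ring A), which should give the all-cis arrangement. The step needs internal rather than external (C9–C8) cyclopropane scission, secured by formation of the secondary ring radical as in the oxidative ring expansions named, and it needs radical capture to outrun β-hydride loss and reduction, for which the bipyridine-ligated nickel system is chosen; neither 1,1-disubstituted alkene is placed for a 5-exo or 6-exo closure onto C7.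

Step 6
Reactants: 10 keto acetal
Product: 12 (3S,4aS,8aS)-3-(3,3-diethoxyprop-1-en-2-yl)-8a-methyl-5-methylidenedecahydronaphthalene, via hydrazone 11 (not isolated)
Conditions: N2H4·H2O, KOH, diethylene glycol, 130 → 200 °C
Reagents that add atoms: none
Why: Wolff–Kishner reduction under Huang-Minlon conditions should remove the C9 carbonyl through the hydrazone anion with loss of N2, the ketone having no epimerisable α-stereocentre and the acetal and both 1,1-disubstituted alkenes being stable to hot alkali.

Step 7
Reactants: 12 acetal
Product: 13 2-[(2S,4aS,8aS)-4a-methyl-8-methylidenedecahydronaphthalen-2-yl]prop-2-enal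
Conditions: aq. oxalic acid, THF, 25 °C
Reagents that add atoms: water, O
Why: mild acid hydrolysis of the allylic diethyl acetal should free the 2-substituted acrolein without shifting the exocyclic C4 alkene, which needs stronger acid.

Step 8
Reactants: 13 enal; 14 (+)-alantolactone
Product: 15 target spiro dihydropyran lactone
Conditions: 14 (4 equiv, melt), BHT (5 mol %), neat, Ar, 130 °C, sealed tube
Reagents that add atoms: none
Why: thermal hetero-Diels–Alder reaction (concerted [4+2]) in which the enal is the 1-oxadiene and the exocyclic alkene of the α-methylene lactone the dienophile, with the regiochemistry of the acrolein–methacrylate cycloaddition (O to the carbonyl-bearing carbon, CH2 to CH2); the oxadiene should add to the convex face of the cis-fused lactone (the face of H-7 and H-8), which sets the spiro carbon as required, and the excess of 14 suppresses self-dimerisation of the enal.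

**Compound list**

1 | 5-chloropent-1-yne | C#CCCCCl | starting material
2 | 2-methylcyclopent-2-en-1-one | CC1=CCCC1=O | starting material
3 | (5-chloropent-1-en-2-yl)diisobutylaluminium | C=C(CCCCl)[Al](CC(C)C)CC(C)C | intermediate (not isolated)
4 | (3R)-3-(5-chloropent-1-en-2-yl)-2-methylcyclopentan-1-one, C2 epimers | ClCCCC(=C)[C@@H]1CCC(=O)C1C | intermediate
5 | (3aS,7aR)-7a-methyl-4-methylideneoctahydro-1H-inden-1-one, cis-fused | C=C1CCC[C@@]2(C)C(=O)CC[C@@H]12 | intermediate
6 | trimethyl{[(3aS,7aR)-7a-methyl-4-methylidene-3a,4,5,6,7,7a-hexahydro-3H-inden-1-yl]oxy}silane | C=C1CCC[C@@]2(C)C(O[Si](C)(C)C)=CC[C@@H]12 | intermediate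
7 | trimethylsilyl ether of 8 (cyclopropane drawn on the face of the 7a-methyl; the other face isomer would serve equally) | C=C1CCC[C@@]2(C)[C@]3(O[Si](C)(C)C)C[C@@H]3C[C@@H]12 | intermediate (not isolated)
8 | tricyclic cyclopropanol: (3aS,7aR)-cis-hydrindane of 5 with CH2 bridging C1 and C2, OH on C1, cyclopropane cis to the 7a-methyl | C=C1CCC[C@@]2(C)[C@]3(O)C[C@@H]3C[C@@H]12 | intermediate
9 | 2-bromo-3,3-diethoxyprop-1-ene | C=C(Br)C(OCC)OCC | starting material
10 | (3R,4aS,8aR)-3-(3,3-diethoxyprop-1-en-2-yl)-8a-methyl-5-methylideneoctahydronaphthalen-1(2H)-one | C=C1CCC[C@@]2(C)C(=O)C[C@H](C(=C)C(OCC)OCC)C[C@@H]12 | intermediate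
11 | hydrazone of 10 | C=C1CCC[C@@]2(C)C(=NN)C[C@H](C(=C)C(OCC)OCC)C[C@@H]12 | intermediate (not isolated)
12 | (3S,4aS,8aS)-3-(3,3-diethoxyprop-1-en-2-yl)-8a-methyl-5-methylidenedecahydronaphthalene (descriptors differ from 10 by CIP priority only) | C=C1CCC[C@@]2(C)CC[C@H](C(=C)C(OCC)OCC)C[C@@H]12 | intermediate
13 | 2-[(2S,4aS,8aS)-4a-methyl-8-methylidenedecahydronaphthalen-2-yl]prop-2-enal | C=C1CCC[C@@]2(C)CC[C@H](C(=C)C=O)C[C@@H]12 | intermediate
14 | (+)-alantolactone, (3aR,5S,8aR,9aR)-5,8a-dimethyl-3-methylidene-3a,5,6,7,8,8a,9,9a-octahydronaphtho[2,3-b]furan-2(3H)-one | C=C1C(=O)O[C@@H]2C[C@@]3(C)CCC[C@H](C)C3=C[C@H]12 | starting material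
15 | hetero-Diels–Alder adduct of 13 and 14: 3,4-dihydro-2H-pyran spiro-fused at the former C11 of alantolactone (spiro carbon R, pyran oxygen on the face of H-7 and H-8), decalin at pyran C5 | C=C1CCC[C@@]2(C)CC[C@H](C3=CO[C@@]4(CC3)C(=O)O[C@@H]3C[C@@]5(C)CCC[C@H](C)C5=C[C@@H]34)C[C@@H]12 | target

**Count and risks**

Total step count: 8. Longest linear sequence: 8 steps (1 and 2 to 15); 9 and 14 enter as bought materials.

Steps most likely to fail:

Step 5. The alkoxy radical may open the external cyclopropane bond, or nickel may open the cyclopropanol by a two-electron homoenolate path, so that no ring enlargement occurs. The secondary alkylnickel may lose β-hydride, or face control at C7 may be weak. The fallback sets out from 7, isolated after the cyclopropanation without methanolysis, and from 9. FeCl3 in DMF at 0 °C opens the C9–C7 bond with chlorine transfer to give the β-chloro ketone F1, and NaOAc in MeOH eliminates HCl to the enone F2 (C9 ketone, C7=C8). In parallel 9 is converted by bromine–lithium exchange (n-BuLi, THF, −78 °C) into (3,3-diethoxyprop-1-en-2-yl)lithium F3 and with CuI (0.5 equiv) into lithium bis(3,3-diethoxyprop-1-en-2-yl)cuprate F4. Conjugate addition of F4 to F2 (THF, −78 → −20 °C, aq. NH4Cl) should occur axially and anti to C4 of ring A, giving the same all-cis ketone. The route is rejoined at 10.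

Step 8. The enal may dimerise or polymerise at the temperature the cycloaddition needs, or the facial selectivity on the lactone may be poor. The fallback sets out from 14 and builds the pyran stepwise. Weitz–Scheffer epoxidation (t-BuOOH, DBU, CH2Cl2) of the exocyclic alkene from the convex face gives the spiro-epoxide F5. MgI2 in Et2O opens it at the CH2 terminus to the iodohydrin F6, which already carries the tertiary oxygen of the spiro carbon in the required configuration. Giese addition of the primary radical from F6 (Bu3SnH, AIBN, PhH, 80 °C) to the CH2 terminus of enal 13 gives, after hydrogen transfer and closure of the δ-hydroxy aldehyde, the lactol F7. Dehydration (MsCl, Et3N, CH2Cl2, 0 → 40 °C) erases the two epimeric centres of F7. The route is rejoined at 15.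

Step 1. The α-substituted enone may react slowly or with low enantioselectivity. The fallback sets out from 3 and 2. With achiral CuBr·SMe2 as catalyst the conjugate addition gives the racemic chloro ketone F8, and cyclisation under the conditions of step 2 gives the racemic cis-ketone F9. F9 is resolved by preparative chromatography on a chiral stationary phase, and the (3aS,7aR) enantiomer is 5, where the route is rejoined.

**Further compounds**

F1 | step 5 | (4aS,8aR)-3-chloro-8a-methyl-5-methylideneoctahydronaphthalen-1(2H)-one, C3 epimers | C=C1CCC[C@@]2(C)C(=O)CC(Cl)C[C@@H]12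
F2 | step 5 | (4aS,8aR)-8a-methyl-5-methylidene-4a,5,6,7,8,8a-hexahydronaphthalen-1(4H)-one | C=C1CCC[C@@]2(C)C(=O)C=CC[C@@H]12
F3 | step 5 | (3,3-diethoxyprop-1-en-2-yl)lithium | [Li]C(=C)C(OCC)OCC
F4 | step 5 | lithium bis(3,3-diethoxyprop-1-en-2-yl)cuprate | [Li+].C=C([Cu-]C(=C)C(OCC)OCC)C(OCC)OCC
F5 | step 8 | spiro-epoxide of 14 at the exocyclic alkene (11,13-epoxyalantolactone, epoxide oxygen on the face of H-7 and H-8) | O1[C@@]2(C1)C(=O)O[C@@H]3C[C@@]4(C)CCC[C@H](C)C4=C[C@H]23
F6 | step 8 | 11-hydroxy-13-iodo-11,13-dihydroalantolactone (hydroxyl on the face of H-7 and H-8) | O[C@@]1(CI)C(=O)O[C@@H]2C[C@@]3(C)CCC[C@H](C)C3=C[C@H]12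
F7 | step 8 | lactol: 2-hydroxytetrahydropyran corresponding to 15 plus water, epimers at the lactol carbon and its neighbour | C=C1CCC[C@@]2(C)CC[C@H](C3C(O)O[C@@]4(CC3)C(=O)O[C@@H]3C[C@@]5(C)CCC[C@H](C)C5=C[C@@H]34)C[C@@H]12
F8 | step 1 | racemic 3-(5-chloropent-1-en-2-yl)-2-methylcyclopentan-1-one | ClCCCC(=C)C1CCC(=O)C1C
F9 | step 1 | racemic cis-7a-methyl-4-methylideneoctahydro-1H-inden-1-one (both enantiomers written) | C=C1CCC[C@@]2(C)C(=O)CC[C@@H]12.C=C1CCC[C@]2(C)C(=O)CC[C@H]12
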